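**Retrosynthetic overview**

- The route rests on ring A. Its three oxygen-bearing carbons C5, C7 and C8a all lie ortho or para to the C4 carbonyl, so ring A is carried as a 2,4,6-trifluorobenzoyl unit whose C–F bonds are exchanged for oxygen one after another.
- Target ⇐ quercetin 3-acetate by sulfation at O7, O3' and O4' (O5–H is hydrogen-bonded to C4=O and stays free) ⇐ 3',4',5,7-tetra-O-benzyl-3-O-PMB-quercetin by PMB removal, acetylation at O3 and hydrogenolysis.
- That ether ⇐ 5,7-difluoro-3-(PMB-oxy)flavone by twofold SNAr with benzyloxide at C7 and C5.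
- Difluoroflavone ⇐ 2-(PMB-oxy)-1,3-diketone by intramolecular SNAr forming O1–C8a. Ring C is the only ring made; rings A and B are bought.
- Diketone ⇐ α-(PMB-oxy) ketone + 2,4,6-trifluorobenzoyl chloride (C3–C4 bond); the ketone ⇐ 3,4-bis(benzyloxy)phenyllithium + a glycolic Weinreb amide.

Key step: step 4

Remark: the target is drawn as the free tris(hydrogen sulfate), so the last step ends with cation exchange to the acid form; in practice the compound would be stored as its sodium salt.
Remark: conjugate bases formed by simple deprotonation (alkoxides, enolates) are treated as forms of their numbered parent compounds.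

**Route**

Step 1
Reactants: 1 4-methoxybenzyl alcohol; 2 2-chloro-N-methoxy-N-methylacetamide
Product: 3 N-methoxy-2-[(4-methoxybenzyl)oxy]-N-methylacetamide
Conditions: NaH, THF, 0 °C; then 2, 0 °C → rt
Reagents that add atoms: none
Why: Williamson ether synthesis, in which the sodium alkoxide of 1 displaces the primary chloride activated by the adjacent amide carbonyl, while the Weinreb amide is a poor acyl donor towards alkoxide at this temperature.

Step 2
Reactants: 4 4-bromo-1,2-bis(benzyloxy)benzene; 3 N-methoxy-2-[(4-methoxybenzyl)oxy]-N-methylacetamide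
Product: 6 1-[3,4-bis(benzyloxy)phenyl]-2-[(4-methoxybenzyl)oxy]ethan-1-one, via [3,4-bis(benzyloxy)phenyl]lithium 5 (not isolated)
Conditions: n-BuLi, THF, −78 °C; then 3, −78 → 0 °C; aq. NH4Cl
Reagents that add atoms: none
Why: Bromine–lithium exchange followed by Weinreb ketone synthesis should stop cleanly at the ketone, because the N-methoxy-N-methylamide adduct does not collapse before the quench and the benzyl and PMB ethers tolerate the aryllithium at −78 °C.

Step 3
Reactants: 6 1-[3,4-bis(benzyloxy)phenyl]-2-[(4-methoxybenzyl)oxy]ethan-1-one; 7 2,4,6-trifluorobenzoyl chloride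
Product: 8 (E)-3-[3,4-bis(benzyloxy)phenyl]-3-hydroxy-2-[(4-methoxybenzyl)oxy]-1-(2,4,6-trifluorophenyl)prop-2-en-1-one (chelated enol of the 1,3-diketone)
Conditions: LiN(SiMe3)2 (2.2 equiv), THF, −78 °C; then 7, −78 → −30 °C; AcOH quench at −78 °C
Reagents that add atoms: none
Why: Claisen-type C-acylation of the chelated lithium enolate of an α-alkoxy ketone with an aroyl chloride, in which the second equivalent of base takes up the more acidic product as its lithium diketonate, which is too tightly chelated in cold THF to displace fluoride (and would only give 9 early if it did).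

Step 4
Reactants: 8 (E)-3-[3,4-bis(benzyloxy)phenyl]-3-hydroxy-2-[(4-methoxybenzyl)oxy]-1-(2,4,6-trifluorophenyl)prop-2-en-1-one
Product: 9 2-[3,4-bis(benzyloxy)phenyl]-5,7-difluoro-3-[(4-methoxybenzyl)oxy]-4H-chromen-4-one
Conditions: K2CO3 (1.5 equiv), dry DMF, 25 → 50 °C
Reagents that add atoms: none
Why: K2CO3 deprotonates the 1,3-dicarbonyl unit of 8, and the enolate oxygen on the carbon that bears ring B adds to an ortho C–F carbon of the trifluorophenyl ring, giving a Meisenheimer-type anion stabilised by the C4 carbonyl and inductively by the two fluorines meta to the site of attack; loss of fluoride then forms the O1–C8a bond. The closest known reaction type is the carbonate-mediated intramolecular SNAr cyclisation of 1-(2-fluoroaryl)-1,3-diketones to chromones and flavones. Ring C closes as a six-membered ring (O1, C2, C3, C4, C4a, C8a) by ipso attack of oxygen on an sp2 aryl carbon followed by elimination. No stereocentre is created. The step needs O-attack in preference to C-attack and a single site of attack, and the substrate secures both: the fully substituted central carbon and the carbonyl oxygen next to ring A could each only form a four-membered ring, and the two ortho fluorides are interchanged by rotation about the aryl–carbonyl bond, so either gives the same product. The fluorides left at C5 and C7 are inert to carbonate and stay ortho and para to the C4 carbonyl for the exchange in step 5.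

Step 5
Reactants: 9 2-[3,4-bis(benzyloxy)phenyl]-5,7-difluoro-3-[(4-methoxybenzyl)oxy]-4H-chromen-4-one; 10 benzyl alcohol
Product: 12 5,7-bis(benzyloxy)-2-[3,4-bis(benzyloxy)phenyl]-3-[(4-methoxybenzyl)oxy]-4H-chromen-4-one, via 7-benzyloxy-5-fluoroflavone 11 (not isolated)
Conditions: 10 (3 equiv), NaH (2.6 equiv), THF, 0 °C; then 9 in DMF, 0 → 45 °C
Reagents that add atoms: none
Why: Twofold SNAr with sodium benzyloxide should exchange C7–F (para to C4=O) first and then C5–F (ortho to C4=O, helped by sodium coordination to the carbonyl oxygen), while addition of alkoxide at C2 is reversible under anhydrous conditions because reclosure regenerates the chromone.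

Step 6
Reactants: 12 5,7-bis(benzyloxy)-2-[3,4-bis(benzyloxy)phenyl]-3-[(4-methoxybenzyl)oxy]-4H-chromen-4-one
Product: 13 5,7-bis(benzyloxy)-2-[3,4-bis(benzyloxy)phenyl]-3-hydroxy-4H-chromen-4-one
Conditions: DDQ (1.3 equiv), CH2Cl2/pH 7 phosphate buffer (10:1), 0 °C → rt
Reagents that add atoms: none
Why: Oxidative PMB ether cleavage, in which DDQ abstracts hydride from the 4-methoxybenzylic position and water hydrolyses the resulting oxocarbenium ion, whereas the unactivated benzyl ethers are oxidised far more slowly.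

Step 7
Reactants: 13 5,7-bis(benzyloxy)-2-[3,4-bis(benzyloxy)phenyl]-3-hydroxy-4H-chromen-4-one
Product: 14 5,7-bis(benzyloxy)-2-[3,4-bis(benzyloxy)phenyl]-4-oxo-4H-chromen-3-yl acetate
Conditions: Ac2O (1.5 equiv), pyridine, DMAP (cat.), CH2Cl2, 0 °C → rt
Reagents that add atoms: acetic anhydride, CC(=O)OC(C)=O
Why: DMAP-catalysed O-acylation at O3–H, the only free hydroxyl group in 13.

Step 8
Reactants: 14 5,7-bis(benzyloxy)-2-[3,4-bis(benzyloxy)phenyl]-4-oxo-4H-chromen-3-yl acetate
Product: 15 2-(3,4-dihydroxyphenyl)-5,7-dihydroxy-4-oxo-4H-chromen-3-yl acetate (quercetin 3-acetate)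
Conditions: H2 (1 atm), 10% Pd/C, EtOAc/THF, rt
Reagents that add atoms: none
Why: Catalytic hydrogenolysis of the four benzyl aryl ethers in a neutral, non-nucleophilic solvent should leave the O3 enol acetate and the chromone C2=C3 bond untouched.

Step 9
Reactants: 15 2-(3,4-dihydroxyphenyl)-5,7-dihydroxy-4-oxo-4H-chromen-3-yl acetate
Product: 16 target
Conditions: SO3·pyridine (about 4 equiv per hydroxyl to be sulfated), dry DMF, 0 → 25 °C; Sephadex LH-20; Dowex 50W (H+ form), 0 °C, lyophilise
Reagents that add atoms: sulfur trioxide–pyridine complex, O=S(=O)([O-])[n+]1ccccc1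
Why: O-sulfation of phenols with an SO3–amine complex should take O7, O3' and O4' and spare O5–H, which is deactivated by its hydrogen bond to the C4 carbonyl, while the anhydrous, near-neutral medium preserves the O3 acetate.

**Compound list**

1 | 4-methoxybenzyl alcohol | COc1ccc(CO)cc1 | starting material
2 | 2-chloro-N-methoxy-N-methylacetamide | CON(C)C(=O)CCl | starting material
3 | N-methoxy-2-[(4-methoxybenzyl)oxy]-N-methylacetamide | CON(C)C(=O)COCc1ccc(OC)cc1 | intermediate
4 | 4-bromo-1,2-bis(benzyloxy)benzene | Brc1ccc(OCc2ccccc2)c(OCc2ccccc2)c1 | starting material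
5 | [3,4-bis(benzyloxy)phenyl]lithium | [Li]c1ccc(OCc2ccccc2)c(OCc2ccccc2)c1 | intermediate
6 | 1-[3,4-bis(benzyloxy)phenyl]-2-[(4-methoxybenzyl)oxy]ethan-1-one | COc1ccc(COCC(=O)c2ccc(OCc3ccccc3)c(OCc3ccccc3)c2)cc1 | intermediate
7 | 2,4,6-trifluorobenzoyl chloride | O=C(Cl)c1c(F)cc(F)cc1F | starting material
8 | (E)-3-[3,4-bis(benzyloxy)phenyl]-3-hydroxy-2-[(4-methoxybenzyl)oxy]-1-(2,4,6-trifluorophenyl)prop-2-en-1-one (chelated enol, hydroxyl cis to the trifluorobenzoyl carbonyl; in equilibrium with the diketo tautomer) | O/C(c1ccc(OCc2ccccc2)c(OCc2ccccc2)c1)=C(OCc1ccc(OC)cc1)\C(=O)c1c(F)cc(F)cc1F | intermediate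
9 | 2-[3,4-bis(benzyloxy)phenyl]-5,7-difluoro-3-[(4-methoxybenzyl)oxy]-4H-chromen-4-one | O=c1c(OCc2ccc(OC)cc2)c(-c2ccc(OCc3ccccc3)c(OCc3ccccc3)c2)oc2cc(F)cc(F)c12 | intermediate
10 | benzyl alcohol | OCc1ccccc1 | starting material
11 | 7-(benzyloxy)-2-[3,4-bis(benzyloxy)phenyl]-5-fluoro-3-[(4-methoxybenzyl)oxy]-4H-chromen-4-one | O=c1c(OCc2ccc(OC)cc2)c(-c2ccc(OCc3ccccc3)c(OCc3ccccc3)c2)oc2cc(OCc3ccccc3)cc(F)c12 | intermediate
12 | 5,7-bis(benzyloxy)-2-[3,4-bis(benzyloxy)phenyl]-3-[(4-methoxybenzyl)oxy]-4H-chromen-4-one | O=c1c(OCc2ccc(OC)cc2)c(-c2ccc(OCc3ccccc3)c(OCc3ccccc3)c2)oc2cc(OCc3ccccc3)cc(OCc3ccccc3)c12 | intermediate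
13 | 5,7-bis(benzyloxy)-2-[3,4-bis(benzyloxy)phenyl]-3-hydroxy-4H-chromen-4-one | O=c1c(O)c(-c2ccc(OCc3ccccc3)c(OCc3ccccc3)c2)oc2cc(OCc3ccccc3)cc(OCc3ccccc3)c12 | intermediate
14 | 5,7-bis(benzyloxy)-2-[3,4-bis(benzyloxy)phenyl]-4-oxo-4H-chromen-3-yl acetate | CC(=O)Oc1c(-c2ccc(OCc3ccccc3)c(OCc3ccccc3)c2)oc2cc(OCc3ccccc3)cc(OCc3ccccc3)c2c1=O | intermediate
15 | 2-(3,4-dihydroxyphenyl)-5,7-dihydroxy-4-oxo-4H-chromen-3-yl acetate (quercetin 3-acetate) | CC(=O)Oc1c(-c2ccc(O)c(O)c2)oc2cc(O)cc(O)c2c1=O | intermediate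
16 | target | CC(=O)Oc1c(-c2ccc(OS(=O)(=O)O)c(OS(=O)(=O)O)c2)oc2cc(OS(=O)(=O)O)cc(O)c2c1=O | target

**Step count and risks**

Total step count: 9.
Longest linear sequence: 9 steps (1 → 3 → 6 → 8 → 9 → 12 → 13 → 14 → 15 → 16).

Three steps most likely to fail:

Step 9. The risk is incomplete sulfation of the catechol once the first sulfate anion is in place, together with loss of the O3 acetate or of sulfate during isolation of the polyanion. Fallback from 15: the phenols are first converted with 2,2,2-trichloroethyl chlorosulfate, NEt3 and DMAP in THF at 0 °C into the neutral, chromatographable 2-(3,4-bis{[(2,2,2-trichloroethoxy)sulfonyl]oxy}phenyl)-5-hydroxy-4-oxo-7-{[(2,2,2-trichloroethoxy)sulfonyl]oxy}-4H-chromen-3-yl acetate F1. The three sulfate diesters are then unmasked reductively with Zn dust and HCO2NH4 in THF/MeOH at 0 °C, and cation exchange (H+ form) returns to the route at 16.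

Step 5. The risk is that the second fluoride exchange stalls, so that the forcing conditions then needed favour alkoxide addition at C2 and opening of ring C. Fallback from 9: one equivalent of sodium benzyloxide in DMF at −20 → 0 °C should stop at 11, which is isolated. The remaining C5–F is then displaced with (E)-benzaldoxime and Cs2CO3 in DMSO at 60–70 °C, a hydroxide surrogate, giving the O-aryl oxime (E)-benzaldehyde O-{7-(benzyloxy)-2-[3,4-bis(benzyloxy)phenyl]-3-[(4-methoxybenzyl)oxy]-4-oxo-4H-chromen-5-yl}oxime F2 (not isolated). Under the same base F2 eliminates to 7-(benzyloxy)-2-[3,4-bis(benzyloxy)phenyl]-5-hydroxy-3-[(4-methoxybenzyl)oxy]-4H-chromen-4-one F3. Benzylation of F3 with BnBr and K2CO3 in DMF at 60 °C rejoins the route at 12. If the first exchange took C5 instead of C7, the same operations would give the regioisomeric phenol and converge on 12 all the same.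

Step 3. The risk is O-acylation of the enolate to an enol ester, or a second acylation, in competition with the C-acylation. Fallback from 6: the lithium enolate (LiN(SiMe3)2, THF, −78 °C) is added to 2,4,6-trifluorobenzaldehyde, which can only react at carbon. This gives the aldol 1-[3,4-bis(benzyloxy)phenyl]-3-hydroxy-2-[(4-methoxybenzyl)oxy]-3-(2,4,6-trifluorophenyl)propan-1-one F4 as a mixture of racemic diastereomers, both of which serve. Oxidation of the secondary alcohol with Dess–Martin periodinane and NaHCO3 in CH2Cl2 returns to the route at 8.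

**Further compounds**

F1 | step 9 | 2-(3,4-bis{[(2,2,2-trichloroethoxy)sulfonyl]oxy}phenyl)-5-hydroxy-4-oxo-7-{[(2,2,2-trichloroethoxy)sulfonyl]oxy}-4H-chromen-3-yl acetate | CC(=O)Oc1c(-c2ccc(OS(=O)(=O)OCC(Cl)(Cl)Cl)c(OS(=O)(=O)OCC(Cl)(Cl)Cl)c2)oc2cc(OS(=O)(=O)OCC(Cl)(Cl)Cl)cc(O)c2c1=O
F2 | step 5 | (E)-benzaldehyde O-{7-(benzyloxy)-2-[3,4-bis(benzyloxy)phenyl]-3-[(4-methoxybenzyl)oxy]-4-oxo-4H-chromen-5-yl}oxime | O=c1c(OCc2ccc(OC)cc2)c(-c2ccc(OCc3ccccc3)c(OCc3ccccc3)c2)oc2cc(OCc3ccccc3)cc(O/N=C/c3ccccc3)c12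
F3 | step 5 | 7-(benzyloxy)-2-[3,4-bis(benzyloxy)phenyl]-5-hydroxy-3-[(4-methoxybenzyl)oxy]-4H-chromen-4-one | O=c1c(OCc2ccc(OC)cc2)c(-c2ccc(OCc3ccccc3)c(OCc3ccccc3)c2)oc2cc(OCc3ccccc3)cc(O)c12
F4 | step 3 | 1-[3,4-bis(benzyloxy)phenyl]-3-hydroxy-2-[(4-methoxybenzyl)oxy]-3-(2,4,6-trifluorophenyl)propan-1-one (mixture of racemic diastereomers, both stereocentres removed on oxidation) | O=C(c1ccc(OCc2ccccc2)c(OCc2ccccc2)c1)C(OCc1ccc(OC)cc1)C(O)c1c(F)cc(F)cc1F
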